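Early on, at 1.25 d, blue shows 5.7% target and red 2.3%. Those are the first points of rising curves, so read the later points to see where each run ends.

common to all: starting material 0.79 M

|  | second substrate | solid reagent | remark | time |
|---|---|---|---|---|
| blue | 0.40 M (fed, over 15 h) | 0.395 M | run made earlier; the fed solution adds 0.10 times the starting volume |  |
| red | 1.6 M (fed, over 15 h) | 0.395 M | run made earlier; the fed solution adds 0.10 times the starting volume |  |
| teal | 0.79 M (fed, over 15 h) | 0.79 M | run made earlier; the fed solution adds 0.10 times the starting volume |  |
| flask | 0.790 M (fed, over 15 h) | 0.395 M | the fed solution adds 0.10 times the starting volume | 15 d |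

| run | time / d | starting material / % | target / % |
|---|---|---|---|
| blue | 1.25 | 95.0 | 5.7 |
| blue | 3.00 | 88.2 | 14.1 |
| blue | 8.00 | 68.4 | 31.7 |
| blue | 20.0 | 68.3 | 33.5 |
| red | 1.25 | 97.6 | 2.3 |
| red | 3.00 | 91.5 | 6.3 |
| red | 8.00 | 83.1 | 18.0 |
| red | 20.0 | 81.1 | 18.7 |
| teal | 1.25 | 95.8 | 4.7 |
| teal | 3.00 | 89.2 | 8.2 |
| teal | 8.00 | 72.9 | 26.4 |
| teal | 20.0 | 50.8 | 51.0 |

(scatter of a reading: 1 percentage point)

- charges are per starting volume, the dose included; the dosed solution carries all of it
- as a solid, counted per litre of solution: solid reagent
- at the start none of the solid reagent is in solution
- the reaction counts as stopped when no species that holds the starting material changes by six tenths of a point or more over the second half of the time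

1. at 15 d, what has stopped the reaction, if anything has (for what has run out or reacted, a solid counts together with what of it has only dissolved) (it is still moving / all of the starting material has reacted / the partner has run out first)
2. how much of the starting material has reacted by 15 d
3. how much target there is at 15 d, in percent of the starting material charged

Keep a ledger of the solid reagent, which becomes partner as it dissolves. Blue's starting material reads 68.4% at 8.00 d and 68.3% at 20.0 d, so blue stands still with starting material left. Red, with blue's solid and more second substrate than blue, reads 18.0% and 18.7% target at those times. Teal, with twice blue's solid and more second substrate than blue, climbs from 26.4% to 51.0% target over the same days. I therefore book the solid as the limiting reagent. This flask has blue's charge of it, so I expect its books to close near 8.00 d, earlier than 15 d.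

Now the entries. Of blue's 0.395 M, target takes 0.265 M, and 0.130 M goes elsewhere. Call partner lost elsewhere per mole of target the loss ratio. Of red's 0.395 M, target takes 0.148 M. As a reading the ratio is 0.493 in blue and 1.67 in red, higher with more second substrate. On a straight line between them, at this flask's 0.790 M, I get 0.876, the flask's loss ratio. Each mole of target then costs one mole of solid plus that ratio, so my reckoning gives 26.6% target. In blue, starting material lost is 31.7% and target 33.5%, so I book conversion at the same figure.

The forecast says the partner has run out first, with conversion 26.5% and target 26%, on the ground that “the solid is the limiting partner”. My target figure stands 0.60 percentage points above its figure.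

The flask gives the partner has run out first, with conversion 26.1% and target 26.1%. At 15.0 d, 0% of the charged solid remains, dissolved or not, beside 74% of the starting material. Its second product 0.160 M and decomposed reagent 0.0114 M, scaled up for the volume the feed added, set against its target, give a loss ratio of 0.917, beside my 0.876.

    partner → decomposed reagent (k = 1.18 × 10⁻⁴ min⁻¹)
    starting material + partner → target (k = 0.00311 M⁻¹ min⁻¹)
    second substrate + partner → second product (k = 0.00267 M⁻¹ min⁻¹)
    solid reagent ⇌ partner, rate k4*(cs4 - [partner]) while solid is left; crystals form when [partner] > cs4 (solubility = 0.290 M, k = 1.21 × 10⁻⁴ min⁻¹)

Take the neighbour charged with 1.6 M of solid reagent. At 0.876, that solid could pay for 108% of the starting material, more than was charged, so its ledger need not close on solid. At 15 d it gives 50.7% target with 51% of its solid still there, dissolved or not, and nothing that was charged has run out.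

The readings are calculated with made-up constants; noise was put on by code.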